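Assumption: the target has no stereocentre (it is achiral), so no enantiocontrol is needed; prenyl = 3-methylbut-2-en-1-yl, and chromone/isoflavone numbering (C-2…C-8, C-1'…C-6') is used in the names.

**Retrosynthetic overview**
1. Target ⇐ (acetate off) ⇐ isoflavone p-quinone. The furan ring (C2–O2') is closed last by a redox-neutral cyclisation of the ring B quinone onto C-2, the quinone-level form of the oxidative 2'-hydroxyisoflavone → coumaronochromone closure.
2. Isoflavone quinone ⇐ C3–C1' bond by C–H/C–H coupling of a fully decorated ring A/C chromone with 2,2-dimethyl-2H-chromene-5,8-dione.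
3. Chromone ⇐ 6,8-di-C-prenyl-5,7-dihydroxychromone by proton-triggered cyclisation of the 6-prenyl group onto 5-OH (a 7-acetate blocks every other mode); γ-pyrone from di-C-prenylated phloroacetophenone plus one carbon.
4. Chromenequinone ⇐ ortho-prenyl-2,5-dimethoxyphenol by oxidative prenyl → chromene cyclisation, then oxidative demethylation.
5. Ring order: ring C (γ-pyrone), then the dihydropyran on ring A; the chromene on ring B in a separate branch; the furan last.

**Route**

Step 1
Reactants: 1 2,4,6-trihydroxyacetophenone; 2 prenyl bromide (2.2 equiv)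
Product: 3 1-[2,4,6-trihydroxy-3,5-bis(3-methylbut-2-en-1-yl)phenyl]ethanone
Conditions: 10% aq. KOH, 0 °C → rt; acidify, chromatography
Reagents that add atoms: prenyl bromide CC(C)=CCBr
Why: Phenoxide C-alkylation (aromatic prenylation as in the biosynthesis) at the two doubly activated ring positions, water favouring C- over O-attack; the symmetric 3,5-di-C-prenyl product is separated from mono- and over-alkylated material (modest yield expected).

Step 2
Reactants: 3 1-[2,4,6-trihydroxy-3,5-bis(3-methylbut-2-en-1-yl)phenyl]ethanone; 4 N,N-dimethylformamide dimethyl acetal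
Product: 6 5,7-dihydroxy-6,8-diprenyl-4H-chromen-4-one, via enaminone 5 (not isolated)
Conditions: DMF-DMA (3 equiv), PhMe, 80 °C; evaporate; then AcOH, 70 °C
Reagents that add atoms: N,N-dimethylformamide dimethyl acetal COC(OC)N(C)C
Why: Condensation of the acetyl CH3 with the amide acetal gives the enaminone, and acid-triggered addition–elimination by an ortho-OH (both are equivalent) with loss of Me2NH closes the γ-pyrone (enaminone chromone synthesis); AcOH is too weak to touch the prenyl groups.

Step 3
Reactants: 6 5,7-dihydroxy-6,8-diprenyl-4H-chromen-4-one; 7 acetic anhydride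
Product: 9 7-acetoxy-8-prenylchromone carrying a 2,2-dimethyl-3,4-dihydro-2H-pyran ring fused through O-5 and C-6, via 7-O-acetate 8 (not isolated)
Conditions: Ac2O (1.1 equiv), pyridine, CH2Cl2, 0 °C; evaporate; then anhydrous TsOH (0.3 equiv), PhMe, 70 °C
Reagents that add atoms: acetic anhydride CC(=O)OC(C)=O
Why: The non-chelated, more acidic 7-OH is acetylated selectively, then Markovnikov protonation of the 6-prenyl alkene and capture of the tertiary cation by the only free neighbouring hydroxyl (5-OH) gives the 2,2-dimethyldihydropyran (acid-catalysed prenyl hydroalkoxylation), the 8-prenyl group having no free ortho-OH to cyclise onto.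

Step 4
Reactants: 10 2,5-dimethoxyphenol; 2 prenyl bromide
Product: 11 3,6-dimethoxy-2-(3-methylbut-2-en-1-yl)phenol
Conditions: NaH (1.05 equiv), PhMe, 0 °C; prenyl bromide (1.1 equiv), rt
Reagents that add atoms: prenyl bromide CC(C)=CCBr
Why: ortho-Selective C-alkylation of a sodium phenoxide as a tight ion pair in a non-polar solvent (aromatic prenylation), with only one ortho position free.

Step 5
Reactants: 11 3,6-dimethoxy-2-(3-methylbut-2-en-1-yl)phenol
Product: 13 2,2-dimethyl-2H-chromene-5,8-dione, via dimethoxychromene 12 (not isolated)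
Conditions: DDQ (1.05 equiv), PhH, 80 °C; filter, evaporate; then (NH4)2Ce(NO3)6 (2.5 equiv), MeCN–H2O, 0 °C
Reagents that add atoms: water O
Why: DDQ abstracts hydride from the benzylic prenyl CH2 to give an o-quinone methide that closes by 6π-oxa-electrocyclisation to the 2,2-dimethylchromene (one phenol oxygen, so one regioisomer), and (NH4)2Ce(NO3)6 then oxidatively demethylates the para-dimethoxy pair to the p-quinone without attacking the chromene alkene.

Step 6
Reactants: 9 7-acetoxy-8-prenylchromone carrying the O-5/C-6-fused 2,2-dimethyldihydropyran; 13 2,2-dimethyl-2H-chromene-5,8-dione (1.5 equiv)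
Product: 14 isoflavone quinone: compound 9 bearing at C-3 the 2,2-dimethyl-5,8-dioxo-5,8-dihydro-2H-chromen-6-yl group
Conditions: Pd(OAc)2 (15 mol %), AgOAc (2.5 equiv), PivOH (3 equiv), DCE, 80 °C
Reagents that add atoms: none
Why: Dehydrogenative Heck-type (Fujiwara–Moritani) C–H/C–H coupling: divalent palladium palladates C-3 of the chromone (the nucleophilic α-carbon of the vinylogous ester), the aryl group is delivered to C-6 of 13 (β to the more electrophilic C-8 carbonyl, the usual 2-alkoxyquinone regiochemistry), and β-hydride elimination with AgOAc re-oxidation gives the quinone.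

Step 7
Reactants: 14 isoflavone quinone
Product: 16 target coumaronochromone (ring A: O-5/C-6 2,2-dimethyldihydropyran, 7-OH, 8-prenyl; ring B: O-2' bonded to C-2 as the furan, 2,2-dimethyl-2H-pyran fused at C-3'/O-4', 5'-OH), via target 7-O-acetate 15 (not isolated)
Conditions: Sc(OTf)3 (10 mol %), 4 Å MS, CH2Cl2 (0.01 M), 0 °C → rt, Ar; then MeOH, K2CO3 (30 mol %), 0 °C; AcOH quench
Reagents that add atoms: none
Why: Proposed new method: Sc(OTf)3 chelated between the C-4 carbonyl and the O-5 ether turns the chromone into a 4-metalloxybenzopyrylium whose C-2 is attacked 5-exo by the adjacent quinone carbonyl oxygen (the electron-rich, vinylogous-ester-like C=O next to the chromene carbon), and loss of the C-2 proton aromatises ring B to the 5'-phenol, so the quinone acts as the internal oxidant and the net change is an isomerisation; the closest known reaction types are the acid- or light-induced cyclisation of 2-arylbenzoquinones to 2-hydroxydibenzofurans and Lewis-acid quinone/enol ether [3+2] benzofuran annulations, and the K2CO3/MeOH stage is a routine aryl acetate methanolysis.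

**Compound list**
1 | 2,4,6-trihydroxyacetophenone | CC(=O)c1c(O)cc(O)cc1O | starting material
2 | prenyl bromide (1-bromo-3-methylbut-2-ene) | CC(C)=CCBr | starting material
3 | 1-[2,4,6-trihydroxy-3,5-bis(3-methylbut-2-en-1-yl)phenyl]ethanone | CC(=O)c1c(O)c(CC=C(C)C)c(O)c(CC=C(C)C)c1O | intermediate
4 | N,N-dimethylformamide dimethyl acetal | COC(OC)N(C)C | starting material
5 | (E)-3-(dimethylamino)-1-[2,4,6-trihydroxy-3,5-bis(3-methylbut-2-en-1-yl)phenyl]prop-2-en-1-one | CN(C)/C=C/C(=O)c1c(O)c(CC=C(C)C)c(O)c(CC=C(C)C)c1O | intermediate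
6 | 5,7-dihydroxy-6,8-bis(3-methylbut-2-en-1-yl)-4H-chromen-4-one | O=c1ccoc2c(CC=C(C)C)c(O)c(CC=C(C)C)c(O)c12 | intermediate
7 | acetic anhydride | CC(=O)OC(C)=O | starting material
8 | 5-hydroxy-6,8-bis(3-methylbut-2-en-1-yl)-4-oxo-4H-chromen-7-yl acetate | CC(=O)Oc1c(CC=C(C)C)c(O)c2c(=O)ccoc2c1CC=C(C)C | intermediate
9 | 7-acetoxy-8-prenylchromone with a 2,2-dimethyl-3,4-dihydro-2H-pyran fused through O-5 and C-6 (dihydropyrano[2,3-f]chromen-4-one skeleton) | O=c1ccoc2c(CC=C(C)C)c(OC(C)=O)c3CCC(C)(C)Oc3c12 | intermediate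
10 | 2,5-dimethoxyphenol | COc1ccc(OC)c(O)c1 | starting material
11 | 3,6-dimethoxy-2-(3-methylbut-2-en-1-yl)phenol | COc1ccc(OC)c(CC=C(C)C)c1O | intermediate
12 | 5,8-dimethoxy-2,2-dimethyl-2H-chromene | COc1ccc(OC)c2c1OC(C)(C)C=C2 | intermediate
13 | 2,2-dimethyl-2H-chromene-5,8-dione | CC1(C)C=CC2=C(O1)C(=O)C=CC2=O | intermediate
14 | isoflavone quinone: 9 substituted at C-3 by 2,2-dimethyl-5,8-dioxo-5,8-dihydro-2H-chromen-6-yl | CC1(C)C=CC2=C(O1)C(=O)C=C(C2=O)c1coc2c(CC=C(C)C)c(OC(C)=O)c3CCC(C)(C)Oc3c2c1=O | intermediate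
15 | 7-O-acetate of the target (acetate on the ring A hydroxyl next to the prenyl group) | CC(C)=CCc1c(OC(C)=O)c2c(c3c(=O)c4c(oc13)oc1c3c(c(O)cc14)OC(C)(C)C=C3)OC(C)(C)CC2 | intermediate
16 | target coumaronochromone CNP0081330.0 | CC(C)=CCc1c(O)c2c(c3c(=O)c4c(oc13)oc1c3c(c(O)cc14)OC(C)(C)C=C3)OC(C)(C)CC2 | target

**Totals**
Total steps: 7. Longest linear sequence: 5 (steps 1, 2, 3, 6, 7); steps 4 and 5 form the two-step side branch to 13.

**Three steps most likely to fail, each with one fallback**

Step 6 (C–H/C–H coupling in the presence of prenyl and chromene alkenes). The fallback sets out from 9 and 13 and comes back at 14, replacing palladium C–H activation by enaminone conjugate addition. Excess pyrrolidine in MeOH at rt opens the chromone of 9 by aza-Michael addition and cleaves the acetate, giving (E)-1-[5,7-dihydroxy-2,2-dimethyl-6-prenylchroman-8-yl]-3-(pyrrolidin-1-yl)prop-2-en-1-one F1. F1 is stirred with 13 (2.2 equiv) in AcOH at rt: the enaminone α-carbon adds to C-6 of 13, the chelated phenol re-closes the γ-pyrone with loss of pyrrolidine (six-membered closure should outrun Nenitzescu-type furan closure), and the second equivalent of 13 oxidises the hydroquinone to the 7-hydroxy isoflavone quinone F2. Acetylation of F2 with 7 in pyridine at 0 °C returns 14.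

Step 7 (the new quinone cycloisomerisation). The fallback sets out from 14 and comes back at 16, using the established DDQ dehydrogenative cyclisation of a 2'-hydroxyisoflavone instead. Aqueous Na2S2O4/EtOAc reduces 14 to the 2',5'-dihydroxyisoflavone F3. The less hindered 5'-OH is acetylated selectively (7, 1.0 equiv, pyridine, −20 °C) to the 5'-O-acetyl-2'-hydroxyisoflavone F4, so that the ring can no longer go to the quinone. DDQ (1.2 equiv, dioxane, rt → 60 °C) closes the furan to the target 5',7-di-O-acetate F5, and K2CO3/MeOH at 0 °C removes both acetates to give 16.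

Step 1 (double C-prenylation, known but low-yielding and messy). The fallback sets out from 1 and comes back at 3, moving the prenyl groups from oxygen to carbon. Prenyl bromide 2 (2.2 equiv) with K2CO3 in refluxing acetone O-alkylates the two non-chelated hydroxyls to give 1-[2-hydroxy-4,6-bis(3-methylbut-2-en-1-yloxy)phenyl]ethanone F6. Acid-treated aluminosilicate clay montmorillonite K10 (idealised Al2Si4O10(OH)2·nH2O) in CH2Cl2 at 0 °C then effects a double [1,3] O→C prenyl shift; since only C-3 and C-5 are free, the product is 3.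

**Further compounds**
F1 | step 6 | (E)-1-[5,7-dihydroxy-2,2-dimethyl-6-(3-methylbut-2-en-1-yl)chroman-8-yl]-3-(pyrrolidin-1-yl)prop-2-en-1-one | O=C(/C=C/N1CCCC1)c1c(O)c(CC=C(C)C)c(O)c2CCC(C)(C)Oc12
F2 | step 6 | 7-hydroxy isoflavone quinone (desacetyl-14) | CC1(C)C=CC2=C(O1)C(=O)C=C(C2=O)c1coc2c(CC=C(C)C)c(O)c3CCC(C)(C)Oc3c2c1=O
F3 | step 7 | 2',5'-dihydroxyisoflavone (hydroquinone of 14) | CC1(C)C=Cc2c(O)c(cc(O)c2O1)-c1coc2c(CC=C(C)C)c(OC(C)=O)c3CCC(C)(C)Oc3c2c1=O
F4 | step 7 | 5'-O-acetyl-2'-hydroxyisoflavone (7,5'-diacetate of F3 level) | CC1(C)C=Cc2c(O)c(cc(OC(C)=O)c2O1)-c1coc2c(CC=C(C)C)c(OC(C)=O)c3CCC(C)(C)Oc3c2c1=O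
F5 | step 7 | target 5',7-di-O-acetate | CC(C)=CCc1c(OC(C)=O)c2c(c3c(=O)c4c(oc13)oc1c3c(c(OC(C)=O)cc14)OC(C)(C)C=C3)OC(C)(C)CC2
F6 | step 1 | 1-[2-hydroxy-4,6-bis(3-methylbut-2-en-1-yloxy)phenyl]ethanone | CC(=O)c1c(O)cc(OCC=C(C)C)cc1OCC=C(C)C
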